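You have a neighbour of elm on the bench, charged with 0.51 M of reagent, and you want one rule that tells you where both flasks stop.

| setting | birch | elm | maple |
|---|---|---|---|
| starting material | 0.57 M | 0.57 M | 0.57 M |
| partner | 1.03 M | 1.03 M | 1.03 M |
| reagent | 0.855 M | 0.855 M | 0.855 M |
| temperature | 0 °C | 25 °C | 50 °C |
| time | 30 s | 30 s | 30 s |

    starting material + reagent → open intermediate (k1 = 0.041 /M/s, Ea1 = 69.0 kJ/mol)
    2 second intermediate → homo product (k2 = 0.0037 /M/s, Ea2 = 66.0 kJ/mol)
    reagent + partner → second intermediate (k3 = 0.31 /M/s, Ea3 = 44.0 kJ/mol)
    partner ⇌ dormant form (K4 = 3.4, k4 = 0.024 /s, Ea4 = 92.0 kJ/mol, ΔH4 = 10.0 kJ/mol)
    open intermediate + second intermediate → target (k5 = 0.061 /M/s, Ea5 = 45.0 kJ/mol)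
    (constants at 25 °C)

1. the flask with the highest amount of target, in percent of the starting material charged ("all alike" if they lie within 1.5 percentage points) (birch / elm / maple / all alike)
2. final target, as a percentage of the starting material charged, in birch
3. final target, as a percentage of the starting material charged, in elm
4. final target, as a percentage of the starting material charged, in maple

- a doubled species enters its step squared and goes two at a time
- at 25 °C the constants are as listed, elsewhere as the activation energies and enthalpies make them

Ask first what the end state must be. Reagent feeds two competing steps, one with partner and one with starting material, and each is first order in reagent. Reagent therefore cancels from their ratio. The selectivity factor, the rate constant of the partner step over that of the starting-material step, is 7.56 at 25 °C. If partner is lost to that step and to no other, the fraction of partner left equals the fraction of starting material left raised to that power. Turnover stops when the two losses add up to the reagent charge. Solving that balance by repeated rounds, I expect elm to stop with 83.7% of its starting material left.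

Now see how fast elm gets there, rung by rung. Reagent lives 3.13 s against the partner charge. Starting material lives 28.5 s against the reagent charge, which is longer, so it sees reagent for a short while. Partner enters the dormant form on a scale of 41.7 s, later still, so I leave that step out of the balance. Open intermediate meets second intermediate on a scale of 19.2 s at best, shorter than 30 s, so in elm converted material is shared between open intermediate and target at the reading. In elm, the first half-life of second intermediate by its step to homo product is at least 158 s, longer than the run.

Heat moves the split. From birch to maple the starting-material step speeds up 110 times and the partner step 20 times, so the selectivity factor falls by a factor of 5.49. My bet is maple, and my reckoning goes no further.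

The forecast gave 0.4%, 10.1% and 38.6% for birch, elm and maple, and named maple: “Target formation needs both intermediates to build up, so yield rises steeply with temperature”. The simulation gives 0.387%, 9.78% and 37.3%, with maple highest.

Elm holds 82% of its starting material at 30.0 s, with 3.8% of its reagent left, against my 83.7%. The same selectivity factor gives the neighbour 92.3% left, and it holds 92%, with 0.77% of its reagent left. Birch is read well short of its stop, with 30% of its reagent left, and the time of the reading is one part of its low target: at 300 s birch stands at 6.88% target instead of 0.387%.

The numbers are assumed; the rest is arithmetic.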